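The pyranone ring C is cut at the C2–C3 bond. C2 is a CH bound to the ring oxygen O1, so it can be the methyl carbon of a methoxy group on C8a of ring A, ortho to the C4 ketone. A rhodium carbene at C3, generated from an α-diazo deoxybenzoin, should insert into a C–H bond of that O-methyl group, forming C2–C3 and closing ring C in one operation to give the isoflavanone. The precursor is a hexasubstituted A-ring aryl ketone with 8a-OMe, 7,8-benzyl ethers, 6-OMe and a 5-O-triisopropylsilyl ether, carrying the benzyl-protected B ring on the diazo carbon.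

Key step: step 14

Remark on stereochemistry: the target has no stereocentre and no stereogenic double bond, so it is one achiral compound. The two stereocentres that appear on the way (carbinol 19, C3 of 22) are formed racemic and are removed by oxidation.

Remark on the precursor design: the 5-oxygen is masked as a TIPS ether. It has no C–H next to oxygen, its bulk shields the oxygen lone pairs from the carbene, and it should resist O-to-O silyl transfer in steps 11 and 13 better than a smaller silyl group. The ketone is built by formylation, Grignard addition and oxidation, not by Lewis-acid acylation, so the benzyl ethers never meet a strong Lewis acid.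

Step 1
Reactants: 1 2,3-dihydroxy-4-methoxybenzaldehyde; 2 benzyl bromide
Product: 3 2,3-bis(benzyloxy)-4-methoxybenzaldehyde
Conditions: BnBr, K2CO3, DMF, 60 °C
Reagents that add atoms: benzyl bromide (2), BrCc1ccccc1
Why: Williamson ether synthesis, in which both phenoxides are alkylated while the aldehyde is untouched; benzyl survives every later step and leaves by hydrogenolysis at the end.

Step 2
Reactants: 3 2,3-bis(benzyloxy)-4-methoxybenzaldehyde
Product: 5 2,3-bis(benzyloxy)-4-methoxyphenol, via 2,3-bis(benzyloxy)-4-methoxyphenyl formate 4 (not isolated)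
Conditions: mCPBA, CH2Cl2, 0 °C to rt; then K2CO3 (cat.), MeOH, rt
Reagents that add atoms: mCPBA, O=C(OO)c1cccc(Cl)c1
Why: Baeyer–Villiger (Dakin-type) oxidation, in which the electron-rich aryl group (ortho- and para-alkoxy) migrates in the Criegee adduct to give formate 4, and mild methanolysis then frees the phenol without touching the benzyl ethers.

Step 3
Reactants: 5 2,3-bis(benzyloxy)-4-methoxyphenol
Product: 6 2,3-bis(benzyloxy)-1,4-dimethoxybenzene
Conditions: MeI, K2CO3, acetone, reflux
Reagents that add atoms: iodomethane, CI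
Why: Williamson O-methylation of the phenoxide, which makes a C2-symmetric tetraalkoxybenzene whose two remaining C–H positions are equivalent.

Step 4
Reactants: 6 2,3-bis(benzyloxy)-1,4-dimethoxybenzene
Product: 8 3,4-bis(benzyloxy)-2,5-dimethoxybenzaldehyde, via 3,4-bis(benzyloxy)-2,5-dimethoxybenzylidene(dimethyl)iminium chloride 7 (not isolated)
Conditions: POCl3, DMF, 0 to 75 °C; then aq NaOAc
Reagents that add atoms: N,N-dimethylformamide, CN(C)C=O; water, O
Why: Vilsmeier–Haack formylation at a position that is ortho to a methoxy and para to a benzyloxy group; the two free positions are equivalent so only one aldehyde can form, and iminium 7 deactivates the ring against a second attack.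

Step 5
Reactants: 8 3,4-bis(benzyloxy)-2,5-dimethoxybenzaldehyde
Product: 10 3,4-bis(benzyloxy)-2,5-dimethoxyphenol, via 3,4-bis(benzyloxy)-2,5-dimethoxyphenyl formate 9 (not isolated)
Conditions: mCPBA, CH2Cl2, rt; then K2CO3 (cat.), MeOH, rt
Reagents that add atoms: mCPBA, O=C(OO)c1cccc(Cl)c1
Why: a second Baeyer–Villiger oxidation with aryl migration (ortho-OMe, para-OBn) and methanolysis of formate 9 replaces the formyl carbon by the oxygen that becomes the 5-OH.

Step 6
Reactants: 10 3,4-bis(benzyloxy)-2,5-dimethoxyphenol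
Product: 12 3,4-bis(benzyloxy)-6-hydroxy-2,5-dimethoxybenzaldehyde, via 3,4-bis(benzyloxy)-6-(hydroxymethyl)-2,5-dimethoxyphenol 11 (not isolated)
Conditions: MgCl2, Et3N, (CH2O)n, MeCN, reflux; dil. HCl work-up
Reagents that add atoms: formaldehyde (as paraformaldehyde), C=O
Why: magnesium-mediated ortho-formylation (Casnati–Skattebøl), in which the magnesium phenoxide delivers formaldehyde to the only free ring position and the benzylic alkoxide of 11 is oxidised by a second formaldehyde through Oppenauer-type hydride transfer, all without acid that could cleave benzyl ethers.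

Step 7
Reactants: 12 3,4-bis(benzyloxy)-6-hydroxy-2,5-dimethoxybenzaldehyde
Product: 13 3,4-bis(benzyloxy)-2,5-dimethoxy-6-(triisopropylsilyloxy)benzaldehyde
Conditions: TIPSOTf, 2,6-lutidine, CH2Cl2, 0 °C to rt
Reagents that add atoms: triisopropylsilyl trifluoromethanesulfonate, CC(C)[Si](OS(=O)(=O)C(F)(F)F)(C(C)C)C(C)C
Why: silylation of a hindered, hydrogen-bonded phenol with a highly electrophilic silyl triflate and a non-nucleophilic base.

Step 8
Reactants: 14 3-hydroxy-4,5-dimethoxybenzaldehyde; 2 benzyl bromide
Product: 15 3-(benzyloxy)-4,5-dimethoxybenzaldehyde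
Conditions: BnBr, K2CO3, DMF, 50 °C
Reagents that add atoms: benzyl bromide (2), BrCc1ccccc1
Why: Williamson ether synthesis on the single phenol, masking the 3'-OH (which would otherwise undergo O–H insertion in step 14) as an ether that leaves with the others in step 17.

Step 9
Reactants: 15 3-(benzyloxy)-4,5-dimethoxybenzaldehyde
Product: 16 [3-(benzyloxy)-4,5-dimethoxyphenyl]methanol
Conditions: NaBH4, MeOH, 0 °C
Reagents that add atoms: none
Why: borohydride reduction of an aromatic aldehyde to the benzylic alcohol, with all ethers inert.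

Step 10
Reactants: 16 [3-(benzyloxy)-4,5-dimethoxyphenyl]methanol
Product: 17 1-(benzyloxy)-5-(chloromethyl)-2,3-dimethoxybenzene
Conditions: SOCl2, CH2Cl2, 0 °C to rt
Reagents that add atoms: thionyl chloride, ClS(Cl)=O
Why: chlorination of the electron-rich benzylic alcohol through its chlorosulfite; the chloride is preferred over the bromide to limit Wurtz coupling in step 11.

Step 11
Reactants: 17 1-(benzyloxy)-5-(chloromethyl)-2,3-dimethoxybenzene; 13 3,4-bis(benzyloxy)-2,5-dimethoxy-6-(triisopropylsilyloxy)benzaldehyde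
Product: 19 1-[3,4-bis(benzyloxy)-2,5-dimethoxy-6-(triisopropylsilyloxy)phenyl]-2-[3-(benzyloxy)-4,5-dimethoxyphenyl]ethanol (racemic), via [3-(benzyloxy)-4,5-dimethoxybenzyl]magnesium chloride 18 (not isolated)
Conditions: Mg (I2-activated), 2-MeTHF, 0 °C to rt; then 13, THF, −78 to −20 °C; sat. aq NH4Cl
Reagents that add atoms: none
Why: Grignard addition of benzylic reagent 18 to a non-enolisable aldehyde, with low temperature and the covalent magnesium alkoxide keeping the TIPS group on the phenolic oxygen; the carbinol centre forms racemic and is removed in step 12.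

Step 12
Reactants: 19 1-[3,4-bis(benzyloxy)-2,5-dimethoxy-6-(triisopropylsilyloxy)phenyl]-2-[3-(benzyloxy)-4,5-dimethoxyphenyl]ethanol
Product: 20 1-[3,4-bis(benzyloxy)-2,5-dimethoxy-6-(triisopropylsilyloxy)phenyl]-2-[3-(benzyloxy)-4,5-dimethoxyphenyl]ethanone
Conditions: Dess–Martin periodinane, NaHCO3, CH2Cl2, rt
Reagents that add atoms: none
Why: Dess–Martin oxidation of the secondary benzylic alcohol to the deoxybenzoin under buffered, neutral conditions that leave silyl and benzyl ethers intact.

Step 13
Reactants: 20 1-[3,4-bis(benzyloxy)-2,5-dimethoxy-6-(triisopropylsilyloxy)phenyl]-2-[3-(benzyloxy)-4,5-dimethoxyphenyl]ethanone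
Product: 21 2-diazo-1-[3,4-bis(benzyloxy)-2,5-dimethoxy-6-(triisopropylsilyloxy)phenyl]-2-[3-(benzyloxy)-4,5-dimethoxyphenyl]ethanone
Conditions: p-ABSA, DBU, MeCN, 0 °C to rt
Reagents that add atoms: 4-acetamidobenzenesulfonyl azide, CC(=O)Nc1ccc(cc1)S(=O)(=O)N=[N+]=[N-]
Why: Regitz diazo transfer, in which DBU enolises the methylene activated by both aryl and ketone, the enolate attacks the terminal nitrogen of the sulfonyl azide and the triazene collapses to the diazo ketone and the sulfonamide.

Step 14
Reactants: 21 2-diazo-1-[3,4-bis(benzyloxy)-2,5-dimethoxy-6-(triisopropylsilyloxy)phenyl]-2-[3-(benzyloxy)-4,5-dimethoxyphenyl]ethanone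
Product: 22 7,8-bis(benzyloxy)-3-[3-(benzyloxy)-4,5-dimethoxyphenyl]-6-methoxy-5-(triisopropylsilyloxy)chroman-4-one (racemic at C3)
Conditions: Rh2(O2CCPh3)4 (2 mol %), 4 Å MS, CH2Cl2, rt to 40 °C, slow addition of 21
Reagents that add atoms: none
Why: Proposed new method: the dirhodium catalyst expels N2 from 21 to give an electrophilic aryl(aroyl) carbene at C3, whose empty orbital takes up a C–H bond of the 8a-O-methyl group in a concerted three-centre, hydride-transfer-like insertion assisted by the lone pair of the ether oxygen. The closest known reaction types are rhodium(II)-catalysed C–H insertion of ortho-alkoxyaryl α-diazoketones next to the ether oxygen to give chroman-4-ones and the C–H insertion cyclisation of α-aryl-α-diazo ketones; the untested part is a primary O–CH3 site combined with an aryl-substituted carbene in a six-membered closure. Ring C closes by 1,6-insertion through a six-membered transition state made of C3, C4, C4a, C8a, O1 and the methyl carbon (the future C2), helped because both the ketone and the flanked 8a-methoxy group are twisted out of the A-ring plane, which places the methyl group over the carbene. C3 becomes a stereocentre but forms racemic with the achiral catalyst and needs no control because step 15 removes it. The step needs C–H insertion to win over attack on the 8a-oxygen (five-membered oxonium ylide, then methyl shift), Wolff rearrangement and carbene dimerisation; the donor–acceptor carbene, the bulky triphenylacetate ligands, slow addition and the poor migrating ability of methyl (the ylide can only revert) should secure this. Site selectivity lies in the substrate: the 8a-OCH3 holds the only C–H bonds next to oxygen on a position ortho to the ketone, the other ortho oxygen is a TIPS ether without such bonds, and the benzyloxy groups and the 6-OMe sit meta or para to the ketone, out of geometric reach.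

Step 15
Reactants: 22 7,8-bis(benzyloxy)-3-[3-(benzyloxy)-4,5-dimethoxyphenyl]-6-methoxy-5-(triisopropylsilyloxy)chroman-4-one
Product: 23 7,8-bis(benzyloxy)-3-[3-(benzyloxy)-4,5-dimethoxyphenyl]-6-methoxy-5-(triisopropylsilyloxy)-4H-chromen-4-one
Conditions: DDQ, 1,4-dioxane, 90 °C
Reagents that add atoms: none
Why: DDQ dehydrogenation of the isoflavanone through its enol (hydride abstraction from C2) gives the chromone and erases C3 as a stereocentre, while the silyl ether keeps the 5,8-dioxygenated ring from being oxidised to a quinone.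

Step 16
Reactants: 23 7,8-bis(benzyloxy)-3-[3-(benzyloxy)-4,5-dimethoxyphenyl]-6-methoxy-5-(triisopropylsilyloxy)-4H-chromen-4-one
Product: 24 7,8-bis(benzyloxy)-3-[3-(benzyloxy)-4,5-dimethoxyphenyl]-5-hydroxy-6-methoxy-4H-chromen-4-one
Conditions: TBAF, AcOH, THF, 0 °C
Reagents that add atoms: none
Why: fluoride-induced cleavage of the aryl silyl ether, driven by the Si–F bond and the good phenoxide leaving group peri to the carbonyl, with acetic acid buffering to protect the base-sensitive pyranone.

Step 17
Reactants: 24 7,8-bis(benzyloxy)-3-[3-(benzyloxy)-4,5-dimethoxyphenyl]-5-hydroxy-6-methoxy-4H-chromen-4-one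
Product: 25 5,7,8-trihydroxy-3-(3-hydroxy-4,5-dimethoxyphenyl)-6-methoxy-4H-chromen-4-one (5,7,8,3'-tetrahydroxy-6,4',5'-trimethoxyisoflavone)
Conditions: H2 (1 atm), 10% Pd/C, EtOAc–MeOH, rt; filtration under argon
Reagents that add atoms: none
Why: catalytic hydrogenolysis of the three benzyl aryl ethers under neutral conditions, which is faster than reduction of the chromone C2=C3 bond, releases the air-sensitive tetraphenol as the last operation.

Compound list
1 | 2,3-dihydroxy-4-methoxybenzaldehyde | COc1ccc(C=O)c(O)c1O | starting material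
2 | benzyl bromide | BrCc1ccccc1 | starting material
3 | 2,3-bis(benzyloxy)-4-methoxybenzaldehyde | COc1ccc(C=O)c(OCc2ccccc2)c1OCc1ccccc1 | intermediate
4 | 2,3-bis(benzyloxy)-4-methoxyphenyl formate | COc1ccc(OC=O)c(OCc2ccccc2)c1OCc1ccccc1 | intermediate (not isolated)
5 | 2,3-bis(benzyloxy)-4-methoxyphenol | COc1ccc(O)c(OCc2ccccc2)c1OCc1ccccc1 | intermediate
6 | 2,3-bis(benzyloxy)-1,4-dimethoxybenzene | COc1ccc(OC)c(OCc2ccccc2)c1OCc1ccccc1 | intermediate
7 | 3,4-bis(benzyloxy)-2,5-dimethoxybenzylidene(dimethyl)iminium chloride | COc1cc(C=[N+](C)C)c(OC)c(OCc2ccccc2)c1OCc1ccccc1.[Cl-] | intermediate (not isolated)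
8 | 3,4-bis(benzyloxy)-2,5-dimethoxybenzaldehyde | COc1cc(C=O)c(OC)c(OCc2ccccc2)c1OCc1ccccc1 | intermediate
9 | 3,4-bis(benzyloxy)-2,5-dimethoxyphenyl formate | COc1cc(OC=O)c(OC)c(OCc2ccccc2)c1OCc1ccccc1 | intermediate (not isolated)
10 | 3,4-bis(benzyloxy)-2,5-dimethoxyphenol | COc1cc(O)c(OC)c(OCc2ccccc2)c1OCc1ccccc1 | intermediate
11 | 3,4-bis(benzyloxy)-6-(hydroxymethyl)-2,5-dimethoxyphenol (formed as its magnesium salt) | COc1c(CO)c(O)c(OC)c(OCc2ccccc2)c1OCc1ccccc1 | intermediate (not isolated)
12 | 3,4-bis(benzyloxy)-6-hydroxy-2,5-dimethoxybenzaldehyde | COc1c(C=O)c(O)c(OC)c(OCc2ccccc2)c1OCc1ccccc1 | intermediate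
13 | 3,4-bis(benzyloxy)-2,5-dimethoxy-6-(triisopropylsilyloxy)benzaldehyde | COc1c(C=O)c(O[Si](C(C)C)(C(C)C)C(C)C)c(OC)c(OCc2ccccc2)c1OCc1ccccc1 | intermediate
14 | 3-hydroxy-4,5-dimethoxybenzaldehyde | COc1cc(C=O)cc(O)c1OC | starting material
15 | 3-(benzyloxy)-4,5-dimethoxybenzaldehyde | COc1cc(C=O)cc(OCc2ccccc2)c1OC | intermediate
16 | [3-(benzyloxy)-4,5-dimethoxyphenyl]methanol | COc1cc(CO)cc(OCc2ccccc2)c1OC | intermediate
17 | 1-(benzyloxy)-5-(chloromethyl)-2,3-dimethoxybenzene | COc1cc(CCl)cc(OCc2ccccc2)c1OC | intermediate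
18 | [3-(benzyloxy)-4,5-dimethoxybenzyl]magnesium chloride | COc1cc(C[Mg]Cl)cc(OCc2ccccc2)c1OC | intermediate (not isolated)
19 | 1-[3,4-bis(benzyloxy)-2,5-dimethoxy-6-(triisopropylsilyloxy)phenyl]-2-[3-(benzyloxy)-4,5-dimethoxyphenyl]ethanol, racemic | COc1c(C(O)Cc2cc(OC)c(OC)c(OCc3ccccc3)c2)c(O[Si](C(C)C)(C(C)C)C(C)C)c(OC)c(OCc2ccccc2)c1OCc1ccccc1 | intermediate
20 | 1-[3,4-bis(benzyloxy)-2,5-dimethoxy-6-(triisopropylsilyloxy)phenyl]-2-[3-(benzyloxy)-4,5-dimethoxyphenyl]ethanone | COc1c(C(=O)Cc2cc(OC)c(OC)c(OCc3ccccc3)c2)c(O[Si](C(C)C)(C(C)C)C(C)C)c(OC)c(OCc2ccccc2)c1OCc1ccccc1 | intermediate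
21 | 2-diazo-1-[3,4-bis(benzyloxy)-2,5-dimethoxy-6-(triisopropylsilyloxy)phenyl]-2-[3-(benzyloxy)-4,5-dimethoxyphenyl]ethanone | COc1c(C(=O)C(=[N+]=[N-])c2cc(OC)c(OC)c(OCc3ccccc3)c2)c(O[Si](C(C)C)(C(C)C)C(C)C)c(OC)c(OCc2ccccc2)c1OCc1ccccc1 | intermediate
22 | 7,8-bis(benzyloxy)-3-[3-(benzyloxy)-4,5-dimethoxyphenyl]-6-methoxy-5-(triisopropylsilyloxy)chroman-4-one, racemic at C3 | O=C1C(c2cc(OC)c(OC)c(OCc3ccccc3)c2)COc2c(OCc3ccccc3)c(OCc3ccccc3)c(OC)c(O[Si](C(C)C)(C(C)C)C(C)C)c12 | intermediate
23 | 7,8-bis(benzyloxy)-3-[3-(benzyloxy)-4,5-dimethoxyphenyl]-6-methoxy-5-(triisopropylsilyloxy)-4H-chromen-4-one | O=c1c(-c2cc(OC)c(OC)c(OCc3ccccc3)c2)coc2c(OCc3ccccc3)c(OCc3ccccc3)c(OC)c(O[Si](C(C)C)(C(C)C)C(C)C)c12 | intermediate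
24 | 7,8-bis(benzyloxy)-3-[3-(benzyloxy)-4,5-dimethoxyphenyl]-5-hydroxy-6-methoxy-4H-chromen-4-one | O=c1c(-c2cc(OC)c(OC)c(OCc3ccccc3)c2)coc2c(OCc3ccccc3)c(OCc3ccccc3)c(OC)c(O)c12 | intermediate
25 | 5,7,8,3'-tetrahydroxy-6,4',5'-trimethoxyisoflavone (achiral) | COc1cc(-c2coc3c(O)c(O)c(OC)c(O)c3c2=O)cc(O)c1OC | target

Total step count: 17. Longest linear sequence: 14 steps (steps 1–7 and 11–17); the B-ring branch (steps 8–10) joins at step 11.

Steps most likely to fail

Step 14. The carbene may be diverted to the lone pair of the 8a-oxygen (oxonium ylide and methyl shift to a benzofuranone), may rearrange by aryl migration, or may not reach the unactivated primary C–H bond. The fallback uses known chemistry, sets out from ketone 20 and comes back to the route at isoflavone 23. Magnesium iodide etherate (toluene, 80 °C) should remove only the methyl ether that chelates to the ketone, giving 1-[3,4-bis(benzyloxy)-2-hydroxy-5-methoxy-6-(triisopropylsilyloxy)phenyl]-2-[3-(benzyloxy)-4,5-dimethoxyphenyl]ethanone F1. Heating F1 with DMF dimethyl acetal (toluene, 90 °C) should give (E)-1-[3,4-bis(benzyloxy)-2-hydroxy-5-methoxy-6-(triisopropylsilyloxy)phenyl]-2-[3-(benzyloxy)-4,5-dimethoxyphenyl]-3-(dimethylamino)prop-2-en-1-one F2 (not isolated, geometry of no consequence). F2 closes onto the free hydroxyl with loss of dimethylamine to give 23, so steps 13–15 are bypassed and C2 comes from the acetal carbon.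

Step 11. Wurtz homocoupling may occur while the benzylic Grignard reagent forms, the benzyl nucleophile may attack through its ortho carbon, or the silyl group may move from the phenolic oxygen to the new alkoxide. The fallback replaces organometallic addition by carbonyl homologation with a diazoalkane; it sets out from aldehydes 15 and 13 and comes back at ketone 20. Condensing 15 with tosylhydrazide (MeOH, rt) gives N'-[3-(benzyloxy)-4,5-dimethoxybenzylidene]-4-methylbenzenesulfonohydrazide F3. Heating F3 with K2CO3 and 13 in dioxane (110 °C) releases 1-(benzyloxy)-5-(diazomethyl)-2,3-dimethoxybenzene F4 (not isolated), which adds to the formyl group of 13 and, after a 1,2-hydride shift with loss of nitrogen, should give 20 directly; steps 9, 10 and 12 then fall away.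

Step 17. Hydrogen may also add to the C2=C3 bond, debenzylation may stall on the crowded A ring, or the para-dihydroxy A ring may oxidise in air during work-up. The fallback sets out from 24 and comes back at target 25 without a new compound: boron trichloride with pentamethylbenzene as benzyl-cation scavenger (CH2Cl2, −78 °C) removes the three benzyl groups by Lewis-acid cleavage, without hydrogen, and at this temperature should leave the methyl ethers and the chromone double bond untouched.

Further compounds
F1 | step 14 | 1-[3,4-bis(benzyloxy)-2-hydroxy-5-methoxy-6-(triisopropylsilyloxy)phenyl]-2-[3-(benzyloxy)-4,5-dimethoxyphenyl]ethanone | Oc1c(C(=O)Cc2cc(OC)c(OC)c(OCc3ccccc3)c2)c(O[Si](C(C)C)(C(C)C)C(C)C)c(OC)c(OCc2ccccc2)c1OCc1ccccc1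
F2 | step 14 | (E)-1-[3,4-bis(benzyloxy)-2-hydroxy-5-methoxy-6-(triisopropylsilyloxy)phenyl]-2-[3-(benzyloxy)-4,5-dimethoxyphenyl]-3-(dimethylamino)prop-2-en-1-one | Oc1c(C(=O)/C(c2cc(OC)c(OC)c(OCc3ccccc3)c2)=C/N(C)C)c(O[Si](C(C)C)(C(C)C)C(C)C)c(OC)c(OCc2ccccc2)c1OCc1ccccc1
F3 | step 11 | N'-[(E)-3-(benzyloxy)-4,5-dimethoxybenzylidene]-4-methylbenzenesulfonohydrazide | COc1cc(/C=N/NS(=O)(=O)c2ccc(C)cc2)cc(OCc2ccccc2)c1OC
F4 | step 11 | 1-(benzyloxy)-5-(diazomethyl)-2,3-dimethoxybenzene | COc1cc(C=[N+]=[N-])cc(OCc2ccccc2)c1OC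
F0 | step 17 | none | none
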